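## Retrosynthetic overview

- The target is reached by deacetylation and hydrogenolysis of a benzyl-protected trimer; the top (catechin) and bottom (gallocatechin) heterocycles come intact from the chiral pool.
- Key disconnection: ring C of the middle gallocatechin unit is cut at O1–C2 and at C4a–C4, a formal (3+3) split. One piece is a phenol (ring A of the middle unit already attached to C4 of the top unit). The other is a 1,3-diaryl-2,3-epoxypropan-1-ol (C2–C3–C4 of the middle unit, ring B on C2, C8 of the bottom unit on C4).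
- Enabling feature: C4 of the middle unit is benzylic to C8 of the bottom ring A, which carries O7 and O1 ortho and O5 para, so a carbinol there ionises to a quinone-methide-like cation. C4a of the middle ring A is ortho/para to three oxygens, and after C–C bond formation its phenolic O1 sits five atoms from the benzylic epoxide carbon C2.
- The phenol comes from (+)-catechin by C4 activation and α-selective Friedel–Crafts arylation with 3,5-bis(benzyloxy)phenol. The epoxy carbinol comes from an 8-lithiated perbenzyl gallocatechin and a Sharpless-derived epoxy aldehyde.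
- Ring order: rings C of the top and bottom units pre-exist; ring C of the middle unit is formed last.

Key step: step 12

Assumption: (+)-catechin and (+)-gallocatechin (both 2R,3S) are taken as commercial chiral-pool materials and supply the stereocentres of the top and bottom units unchanged.

## Route

Step 1
Reactants: 1 (+)-catechin
Product: 2 5,7,3',4'-tetra-O-benzyl-(+)-catechin (2R,3S; 3-OH free)
Conditions: BnBr (4.2 equiv), K2CO3, DMF, 0 °C → rt
Reagents that add atoms: benzyl bromide, BrCc1ccccc1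
Why: Williamson etherification; the four phenols are far more acidic than the C3 alcohol, so carbonate benzylates only them and no stereocentre is touched.

Step 2
Reactants: 2 5,7,3',4'-tetra-O-benzyl-(+)-catechin
Product: 3 (2R,3S,4S)-5,7,3',4'-tetra-O-benzyl-4-(2-ethoxyethoxy)flavan-3-ol (4β-ether)
Conditions: DDQ, 2-ethoxyethanol, CH2Cl2, rt
Reagents that add atoms: 2-ethoxyethanol, CCOCCO
Why: Oxidative benzylic etherification: DDQ abstracts hydride from C4, activated by the 5,7-dialkoxy ring A, and the alcohol traps the quinone-methide-type cation, expected mainly by axial attack; the C4 configuration is lost again in step 4 and is of no consequence.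

Step 3
Reactants: 3 4-(2-ethoxyethoxy) ether
Product: 4 (2R,3S,4S)-3-O-acetyl-5,7,3',4'-tetra-O-benzyl-4-(2-ethoxyethoxy)flavan
Conditions: Ac2O, pyridine, DMAP (cat.), rt
Reagents that add atoms: acetic anhydride, CC(=O)OC(C)=O
Why: DMAP-catalysed acylation of the secondary alcohol under basic conditions that leave the acid-labile C4 ether intact; the acetate is installed as a participating group for step 4.

Step 4
Reactants: 4 3-O-acetyl C4 ether; 5 3,5-bis(benzyloxy)phenol (3 equiv)
Product: 6 3-O-acetyl-5,7,3',4'-tetra-O-benzylcatechin-(4α→2)-[3,5-bis(benzyloxy)phenol] (flavan C4 joined 3,4-trans to the ring carbon ortho to the free OH)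
Conditions: TMSOTf (0.3 equiv), CH2Cl2, −78 °C → −40 °C
Reagents that add atoms: none
Why: Lewis-acid-mediated Friedel–Crafts C4-arylation of a 4-alkoxyflavan, the reaction type used for interflavan bonds: the 3β-acetoxy group shields the β-face of the C4 cation so the phenol adds from the α-face (3,4-trans), and the less hindered carbon ortho to OH (two equivalent sites) should be preferred over the carbon between the two benzyloxy groups, with excess 5 suppressing double alkylation.

Step 5
Reactants: 7 (+)-gallocatechin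
Product: 8 3,5,7,3',4',5'-hexa-O-benzyl-(+)-gallocatechin
Conditions: BnBr, K2CO3, DMF, rt; then NaH, 0 °C → rt (one pot, argon)
Reagents that add atoms: benzyl bromide, BrCc1ccccc1
Why: Two-stage Williamson etherification; the air-sensitive pyrogallol and the other phenols are capped with carbonate before NaH is added for the C3 alkoxide, and no stereocentre is touched.

Step 6
Reactants: 8 hexa-O-benzyl-(+)-gallocatechin
Product: 9 8-bromo-3,5,7,3',4',5'-hexa-O-benzyl-(+)-gallocatechin
Conditions: NBS (1.0 equiv), CH2Cl2, −78 °C → rt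
Reagents that add atoms: N-bromosuccinimide, O=C1CCC(=O)N1Br
Why: Electrophilic aromatic bromination; C8 of a 5,7-di-O-benzylflavan is the most nucleophilic arene carbon (ortho/para to three oxygens, more reactive than C6 and than ring B), so one equivalent of NBS at low temperature should brominate there.

Step 7
Reactants: 10 3,4,5-tris(benzyloxy)benzaldehyde
Product: 11 ethyl (E)-3-[3,4,5-tris(benzyloxy)phenyl]prop-2-enoate
Conditions: (EtO)2P(O)CH2CO2Et, NaH, THF, 0 °C → rt
Reagents that add atoms: triethyl phosphonoacetate, CCOC(=O)CP(=O)(OCC)OCC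
Why: Horner–Wadsworth–Emmons olefination with a stabilised phosphonate gives the (E)-ester.

Step 8
Reactants: 11 ethyl (E)-cinnamate
Product: 12 (E)-3-[3,4,5-tris(benzyloxy)phenyl]prop-2-en-1-ol
Conditions: i-Bu2AlH (2.2 equiv), CH2Cl2, −78 °C → 0 °C; Rochelle salt
Reagents that add atoms: none
Why: 1,2-reduction of the α,β-unsaturated ester to the allylic alcohol with retention of the (E)-geometry.

Step 9
Reactants: 12 (E)-cinnamyl alcohol
Product: 13 {(2S,3S)-3-[3,4,5-tris(benzyloxy)phenyl]oxiran-2-yl}methanol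
Conditions: Ti(OiPr)4 (10 mol %), L-(+)-diethyl tartrate (12 mol %), t-BuOOH, 4 Å MS, CH2Cl2, −20 °C
Reagents that add atoms: tert-butyl hydroperoxide, CC(C)(C)OO
Why: Sharpless asymmetric epoxidation; the L-(+)-tartrate complex delivers oxygen to the face of the (E)-allylic alcohol that gives the (2S,3S)-epoxide, which fixes both future stereocentres C2 and C3 of the middle unit.

Step 10
Reactants: 13 (2S,3S)-epoxy alcohol
Product: 14 (2R,3S)-3-[3,4,5-tris(benzyloxy)phenyl]oxirane-2-carbaldehyde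
Conditions: PhI(OAc)2 (1.1 equiv), TEMPO (10 mol %), CH2Cl2, rt
Reagents that add atoms: none
Why: TEMPO/PhI(OAc)2 oxidation of the primary alcohol to the aldehyde under near-neutral conditions that should leave the epoxide and its configuration intact (the descriptor at C2 changes only through the priority change).

Step 11
Reactants: 9 8-bromo-hexa-O-benzylgallocatechin; 14 (2R,3S)-epoxy aldehyde
Product: 16 (hexa-O-benzylgallocatechin-8-yl){(2S,3S)-3-[3,4,5-tris(benzyloxy)phenyl]oxiran-2-yl}methanol as a mixture of carbinol epimers, via 8-lithio-hexa-O-benzylgallocatechin 15 (not isolated)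
Conditions: n-BuLi (1.05 equiv), THF, −78 °C; then 14, −78 °C; aq. NH4Cl; Et3N-washed silica or used crude
Reagents that add atoms: none
Why: Bromine–lithium exchange followed by 1,2-addition of the aryllithium to the aldehyde, which at −78 °C should outrun epoxide opening; the new carbinol centre forms unselectively, which does not matter because it is ionised in step 12.

Step 12
Reactants: 6 phenol (1.2 equiv); 16 epoxy carbinol
Product: 18 protected trimer with the middle 3-OH free, via ring-open epoxy phenol 17 (not isolated)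
Conditions: (PhO)2P(O)OH (10 mol %), 4 Å MS, CH2Cl2, −40 °C → rt
Reagents that add atoms: none
Why: Proposed new method: the phosphoric acid ionises the carbinol of 16, whose carbon is flanked by the 2,4,6-trioxygenated ring A of the bottom unit, to a quinone-methide-like benzylic cation paired with phosphate; the hydrogen-bonded phenol 6 attacks it through the ring carbon ortho to its hydroxyl (Friedel–Crafts alkylation, C4a–C4) to give 17, whose phenolic oxygen then opens the acid-activated epoxide at the benzylic carbon with inversion (O1–C2), a formal (3+3) annulation. The closest known reaction types are the Brønsted-acid-catalysed ortho-alkylation of phenols by quinone-methide-type benzylic cations and the acid-mediated 6-endo cyclisation of o-hydroxybenzyl aryl epoxides to 2,3-trans-flavan-3-ols; their merger in one flask on a 1,3-diaryl-2,3-epoxypropan-1-ol is the new element. The one ring closed, ring C of the middle unit, closes by 6-endo-tet attack of O1 on epoxide carbon C2, which the cation-stabilising 3,4,5-tris(benzyloxy)phenyl group should favour over the 5-exo mode under acid. C3 keeps the configuration set by the Sharpless epoxidation, C2 is set by stereospecific inversion of the (S)-epoxide carbon (2,3-trans), and C4 is set in the Friedel–Crafts event by the adjacent epoxide stereocentre: in the allylic-strain-minimised conformer of the cation (epoxide C–H in the cation plane, facing the ortho benzyloxy group) the arene should add anti to the epoxide C–O bond, which leads to the 3,4-trans, all-equatorial ring. The step needs ortho- and not para-alkylation of the phenol, which the less hindered site between OH and OBn, phosphate-mediated hydrogen-bond delivery and the ring closure that only the ortho adduct can undergo should secure; it also needs ionisation of the carbinol before the epoxide, which the far greater stabilisation of the trioxygenated benzylic cation should secure at low temperature.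

Step 13
Reactants: 18 protected trimer acetate
Product: 19 pentadeca-O-benzyl trimer with the top and middle 3-OH free
Conditions: K2CO3, MeOH/THF, rt
Reagents that add atoms: none
Why: Base-catalysed transesterification removes the acetate; benzyl ethers, interflavan bonds and all stereocentres are inert to mild carbonate.

Step 14
Reactants: 19 pentadeca-O-benzyl trimer
Product: 20 target
Conditions: H2 (1 atm), Pd(OH)2/C, THF/MeOH/H2O, rt; filtration, lyophilisation
Reagents that add atoms: none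
Why: Neutral hydrogenolysis of the fifteen benzyl ethers over Pd(OH)2/C, a standard end game for benzylated proanthocyanidins, should leave the acid-labile interflavan bonds and the stereocentres untouched.

## Compound list

1 | (+)-catechin, (2R,3S) | Oc1cc(O)c2c(c1)O[C@H](c1ccc(O)c(O)c1)[C@@H](O)C2 | starting material
2 | 5,7,3',4'-tetra-O-benzyl-(+)-catechin | c1ccccc1COc1cc(OCc2ccccc2)c2c(c1)O[C@H](c1ccc(OCc3ccccc3)c(OCc3ccccc3)c1)[C@@H](O)C2 | intermediate
3 | (2R,3S,4S)-5,7,3',4'-tetra-O-benzyl-4-(2-ethoxyethoxy)flavan-3-ol | c1ccccc1COc1cc(OCc2ccccc2)c2c(c1)O[C@H](c1ccc(OCc3ccccc3)c(OCc3ccccc3)c1)[C@@H](O)[C@H]2OCCOCC | intermediate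
4 | (2R,3S,4S)-3-O-acetyl-5,7,3',4'-tetra-O-benzyl-4-(2-ethoxyethoxy)flavan | c1ccccc1COc1cc(OCc2ccccc2)c2c(c1)O[C@H](c1ccc(OCc3ccccc3)c(OCc3ccccc3)c1)[C@@H](OC(C)=O)[C@H]2OCCOCC | intermediate
5 | 3,5-bis(benzyloxy)phenol | Oc1cc(OCc2ccccc2)cc(OCc2ccccc2)c1 | starting material
6 | 3-O-acetyl-5,7,3',4'-tetra-O-benzylcatechin-(4α→2)-[3,5-bis(benzyloxy)phenol] | c1ccccc1COc1cc(OCc2ccccc2)c2c(c1)O[C@H](c1ccc(OCc3ccccc3)c(OCc3ccccc3)c1)[C@@H](OC(C)=O)[C@@H]2c1c(OCc2ccccc2)cc(OCc2ccccc2)cc1O | intermediate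
7 | (+)-gallocatechin, (2R,3S) | Oc1cc(O)c2c(c1)O[C@H](c1cc(O)c(O)c(O)c1)[C@@H](O)C2 | starting material
8 | 3,5,7,3',4',5'-hexa-O-benzyl-(+)-gallocatechin | c1ccccc1COc1cc(OCc2ccccc2)c2c(c1)O[C@H](c1cc(OCc3ccccc3)c(OCc3ccccc3)c(OCc3ccccc3)c1)[C@@H](OCc1ccccc1)C2 | intermediate
9 | 8-bromo-3,5,7,3',4',5'-hexa-O-benzyl-(+)-gallocatechin | c1ccccc1COc1cc(OCc2ccccc2)c2c(c1Br)O[C@H](c1cc(OCc3ccccc3)c(OCc3ccccc3)c(OCc3ccccc3)c1)[C@@H](OCc1ccccc1)C2 | intermediate
10 | 3,4,5-tris(benzyloxy)benzaldehyde | O=Cc1cc(OCc2ccccc2)c(OCc2ccccc2)c(OCc2ccccc2)c1 | starting material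
11 | ethyl (E)-3-[3,4,5-tris(benzyloxy)phenyl]prop-2-enoate | CCOC(=O)/C=C/c1cc(OCc2ccccc2)c(OCc2ccccc2)c(OCc2ccccc2)c1 | intermediate
12 | (E)-3-[3,4,5-tris(benzyloxy)phenyl]prop-2-en-1-ol | OC/C=C/c1cc(OCc2ccccc2)c(OCc2ccccc2)c(OCc2ccccc2)c1 | intermediate
13 | {(2S,3S)-3-[3,4,5-tris(benzyloxy)phenyl]oxiran-2-yl}methanol | OC[C@@H]1O[C@H]1c1cc(OCc2ccccc2)c(OCc2ccccc2)c(OCc2ccccc2)c1 | intermediate
14 | (2R,3S)-3-[3,4,5-tris(benzyloxy)phenyl]oxirane-2-carbaldehyde | O=C[C@@H]1O[C@H]1c1cc(OCc2ccccc2)c(OCc2ccccc2)c(OCc2ccccc2)c1 | intermediate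
15 | 8-lithio-3,5,7,3',4',5'-hexa-O-benzyl-(+)-gallocatechin | [Li]c1c(OCc2ccccc2)cc(OCc2ccccc2)c2c1O[C@H](c1cc(OCc3ccccc3)c(OCc3ccccc3)c(OCc3ccccc3)c1)[C@@H](OCc1ccccc1)C2 | intermediate
16 | (hexa-O-benzylgallocatechin-8-yl){(2S,3S)-3-[3,4,5-tris(benzyloxy)phenyl]oxiran-2-yl}methanol, carbinol epimers | OC([C@@H]1O[C@H]1c1cc(OCc2ccccc2)c(OCc2ccccc2)c(OCc2ccccc2)c1)c1c(OCc2ccccc2)cc(OCc2ccccc2)c2c1O[C@H](c1cc(OCc3ccccc3)c(OCc3ccccc3)c(OCc3ccccc3)c1)[C@@H](OCc1ccccc1)C2 | intermediate
17 | ring-open epoxy phenol: 6 alkylated at the ring carbon ortho to OH by the C4 carbon that carries the bottom unit (C8) and the (2S,3S)-aryl-oxiranyl group, C4 configured as in 18 | c1ccccc1COc1cc(OCc2ccccc2)c2c(c1)O[C@H](c1ccc(OCc3ccccc3)c(OCc3ccccc3)c1)[C@@H](OC(C)=O)[C@@H]2c1c(OCc2ccccc2)cc(OCc2ccccc2)c(c1O)[C@H]([C@@H]1O[C@H]1c1cc(OCc2ccccc2)c(OCc2ccccc2)c(OCc2ccccc2)c1)c1c(OCc2ccccc2)cc(OCc2ccccc2)c2c1O[C@H](c1cc(OCc3ccccc3)c(OCc3ccccc3)c(OCc3ccccc3)c1)[C@@H](OCc1ccccc1)C2 | intermediate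
18 | protected trimer acetate | c1ccccc1COc1cc(OCc2ccccc2)c2c(c1)O[C@H](c1ccc(OCc3ccccc3)c(OCc3ccccc3)c1)[C@@H](OC(C)=O)[C@@H]2c1c(OCc2ccccc2)cc(OCc2ccccc2)c2c1O[C@H](c1cc(OCc3ccccc3)c(OCc3ccccc3)c(OCc3ccccc3)c1)[C@@H](O)[C@@H]2c1c(OCc2ccccc2)cc(OCc2ccccc2)c2c1O[C@H](c1cc(OCc3ccccc3)c(OCc3ccccc3)c(OCc3ccccc3)c1)[C@@H](OCc1ccccc1)C2 | intermediate
19 | pentadeca-O-benzyl trimer | c1ccccc1COc1cc(OCc2ccccc2)c2c(c1)O[C@H](c1ccc(OCc3ccccc3)c(OCc3ccccc3)c1)[C@@H](O)[C@@H]2c1c(OCc2ccccc2)cc(OCc2ccccc2)c2c1O[C@H](c1cc(OCc3ccccc3)c(OCc3ccccc3)c(OCc3ccccc3)c1)[C@@H](O)[C@@H]2c1c(OCc2ccccc2)cc(OCc2ccccc2)c2c1O[C@H](c1cc(OCc3ccccc3)c(OCc3ccccc3)c(OCc3ccccc3)c1)[C@@H](OCc1ccccc1)C2 | intermediate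
20 | target | Oc1cc(O)c2c(c1)O[C@H](c1ccc(O)c(O)c1)[C@@H](O)[C@@H]2c1c(O)cc(O)c2c1O[C@H](c1cc(O)c(O)c(O)c1)[C@@H](O)[C@@H]2c1c(O)cc(O)c2c1O[C@H](c1cc(O)c(O)c(O)c1)[C@@H](O)C2 | target

## Summary

Total step count: 14. Longest linear sequence: 8 steps (steps 7–14, from 10).

Steps most likely to fail:

1. Step 12. The risks are poor facial selectivity at C4 in the intermolecular Friedel–Crafts event, alkylation at the carbon para to the phenol or on a benzylated ring A, and 5-exo opening or hydride-shift rearrangement of the epoxide before ring closure. The fallback uses only known interflavan-bond chemistry and sets out from 7 (with 8 and 4 as partners).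
   - 7 is benzylated on its five phenols only (BnBr, K2CO3, DMF) to 5,7,3',4',5'-penta-O-benzylgallocatechin F1.
   - F1 is oxidised at C4 (DDQ, 2-ethoxyethanol) to the 4-(2-ethoxyethoxy) ether F2 and acetylated (Ac2O, pyridine) to the 3-acetate F3.
   - TMSOTf-mediated condensation of F3 with an excess of 8 as C8 nucleophile should give, under acetoxy participation, the 4α→8 dimer acetate F4.
   - A second TMSOTf-mediated condensation of electrophile 4 with F4, which reacts at C8 of its upper unit, should give the trimer diacetate F5.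
   - K2CO3 in MeOH/THF removes both acetates, and the fallback comes back to the route at 19.

2. Step 4. The risks are attack of the C4 cation at the carbon between the two benzyloxy groups (para to OH) and double alkylation of the phenol. The fallback changes the order of bond formation so that the top unit is attached last; it sets out from 5 and 16.
   - The annulation of step 12 is run on the simple phenol 5, whose two ortho carbons are equivalent, to give 5,7,3',4',5'-penta-O-benzylgallocatechin-(4α→8)-hexa-O-benzylgallocatechin F6 with a free 3-OH.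
   - Condensation of F6 with electrophile 4 (TMSOTf, CH2Cl2, −78 °C), which for 5,7-di-O-benzylflavans is known to occur at C8 of the upper unit and 3,4-trans under acetoxy participation, comes back to the route at 18.

3. Step 11. The risks are quench of the hindered aryllithium by benzylic deprotonation and ionisation or rearrangement of the epoxy carbinol on isolation. The fallback builds the same carbon skeleton as a chalcone without an organolithium and sets out from 9.
   - Stille coupling of 9 with tributyl(1-ethoxyvinyl)stannane (Pd(PPh3)4, toluene, 100 °C) gives the 8-(1-ethoxyvinyl) compound F7, which dilute HCl hydrolyses to 8-acetyl-hexa-O-benzylgallocatechin F8.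
   - Claisen–Schmidt condensation of F8 with 10 (KOH, EtOH/THF) gives the (E)-chalcone F9.
   - Juliá–Colonna epoxidation (poly-L-leucine, urea–H2O2, DBU, THF) should give the (2R,3S)-epoxy ketone F10.
   - Reduction with NaBH4/CeCl3·7H2O (MeOH/THF, −40 °C) gives the carbinol epimers and comes back to the route at 16, which is used crude.

## Further compounds

F1 | step 12 | 5,7,3',4',5'-penta-O-benzyl-(+)-gallocatechin | c1ccccc1COc1cc(OCc2ccccc2)c2c(c1)O[C@H](c1cc(OCc3ccccc3)c(OCc3ccccc3)c(OCc3ccccc3)c1)[C@@H](O)C2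
F2 | step 12 | (2R,3S,4S)-5,7,3',4',5'-penta-O-benzyl-4-(2-ethoxyethoxy)-2-arylflavan-3-ol (gallocatechin series) | c1ccccc1COc1cc(OCc2ccccc2)c2c(c1)O[C@H](c1cc(OCc3ccccc3)c(OCc3ccccc3)c(OCc3ccccc3)c1)[C@@H](O)[C@H]2OCCOCC
F3 | step 12 | 3-O-acetyl-5,7,3',4',5'-penta-O-benzyl-4-(2-ethoxyethoxy)gallocatechin | c1ccccc1COc1cc(OCc2ccccc2)c2c(c1)O[C@H](c1cc(OCc3ccccc3)c(OCc3ccccc3)c(OCc3ccccc3)c1)[C@@H](OC(C)=O)[C@H]2OCCOCC
F4 | step 12 | [3-O-acetyl-penta-O-benzylgallocatechin]-(4α→8)-[hexa-O-benzylgallocatechin] | c1ccccc1COc1cc(OCc2ccccc2)c2c(c1)O[C@H](c1cc(OCc3ccccc3)c(OCc3ccccc3)c(OCc3ccccc3)c1)[C@@H](OC(C)=O)[C@@H]2c1c(OCc2ccccc2)cc(OCc2ccccc2)c2c1O[C@H](c1cc(OCc3ccccc3)c(OCc3ccccc3)c(OCc3ccccc3)c1)[C@@H](OCc1ccccc1)C2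
F5 | step 12 | protected trimer diacetate | c1ccccc1COc1cc(OCc2ccccc2)c2c(c1)O[C@H](c1ccc(OCc3ccccc3)c(OCc3ccccc3)c1)[C@@H](OC(C)=O)[C@@H]2c1c(OCc2ccccc2)cc(OCc2ccccc2)c2c1O[C@H](c1cc(OCc3ccccc3)c(OCc3ccccc3)c(OCc3ccccc3)c1)[C@@H](OC(C)=O)[C@@H]2c1c(OCc2ccccc2)cc(OCc2ccccc2)c2c1O[C@H](c1cc(OCc3ccccc3)c(OCc3ccccc3)c(OCc3ccccc3)c1)[C@@H](OCc1ccccc1)C2
F6 | step 4 | [5,7,3',4',5'-penta-O-benzylgallocatechin]-(4α→8)-[hexa-O-benzylgallocatechin], upper 3-OH free | c1ccccc1COc1cc(OCc2ccccc2)c2c(c1)O[C@H](c1cc(OCc3ccccc3)c(OCc3ccccc3)c(OCc3ccccc3)c1)[C@@H](O)[C@@H]2c1c(OCc2ccccc2)cc(OCc2ccccc2)c2c1O[C@H](c1cc(OCc3ccccc3)c(OCc3ccccc3)c(OCc3ccccc3)c1)[C@@H](OCc1ccccc1)C2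
F7 | step 11 | 8-(1-ethoxyvinyl)-hexa-O-benzyl-(+)-gallocatechin | C=C(OCC)c1c(OCc2ccccc2)cc(OCc2ccccc2)c2c1O[C@H](c1cc(OCc3ccccc3)c(OCc3ccccc3)c(OCc3ccccc3)c1)[C@@H](OCc1ccccc1)C2
F8 | step 11 | 8-acetyl-hexa-O-benzyl-(+)-gallocatechin | CC(=O)c1c(OCc2ccccc2)cc(OCc2ccccc2)c2c1O[C@H](c1cc(OCc3ccccc3)c(OCc3ccccc3)c(OCc3ccccc3)c1)[C@@H](OCc1ccccc1)C2
F9 | step 11 | (E)-1-(hexa-O-benzylgallocatechin-8-yl)-3-[3,4,5-tris(benzyloxy)phenyl]prop-2-en-1-one | O=C(/C=C/c1cc(OCc2ccccc2)c(OCc2ccccc2)c(OCc2ccccc2)c1)c1c(OCc2ccccc2)cc(OCc2ccccc2)c2c1O[C@H](c1cc(OCc3ccccc3)c(OCc3ccccc3)c(OCc3ccccc3)c1)[C@@H](OCc1ccccc1)C2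
F10 | step 11 | (hexa-O-benzylgallocatechin-8-yl) {(2R,3S)-3-[3,4,5-tris(benzyloxy)phenyl]oxiran-2-yl} ketone | O=C([C@@H]1O[C@H]1c1cc(OCc2ccccc2)c(OCc2ccccc2)c(OCc2ccccc2)c1)c1c(OCc2ccccc2)cc(OCc2ccccc2)c2c1O[C@H](c1cc(OCc3ccccc3)c(OCc3ccccc3)c(OCc3ccccc3)c1)[C@@H](OCc1ccccc1)C2
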